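## Retrosynthetic overview

1. Labels: rings A, B and C are the three resorcinol rings (A lies only in the eight-membered ring, B is shared by the dihydrofuran and the eight-membered ring, C belongs to the indane). Cf and Cb are C2 and C3 of the dihydrofuran, Ca is the eight-ring CH bearing a 4-hydroxyphenyl group, Ce and Cc are the two CH atoms shared by indane and eight-membered ring (Ce bonded to ring C, Cc to ring B), and Cd is the indane CH bearing the other 4-hydroxyphenyl group. The target comes from its octamethyl ether by O-demethylation.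
2. Key disconnection: the bond from ring C to Ce and the Ca–aryl bond are made together in one palladium cascade. A ring C aryl triflate adds 5-exo across a Z-cyclooctene and the resulting alkylpalladium is captured by 4-methoxyphenylboronic acid; this closes the indane and sets Ce and Ca.
3. Enabling feature: inside the eight-membered ring Ca sits between Ce and an aromatic carbon of ring A, so an alkylpalladium at Ca has no syn β-hydrogen and lives long enough to be arylated. The ring C carbon to be bonded is meta to both ring C oxygens of the target (no Friedel–Crafts closure possible) but ortho to the carbon that bears Cd, so it is carried as an aryl triflate whose oxygen is the lactone oxygen of a temporary dihydrocoumarin ring.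
4. The cyclooctene comes from ring-closing metathesis of a diene made from that dihydrocoumarin (partial reduction, double Wittig, triflation). The lactone comes from 5,7-dimethoxycoumarin by rhodium-catalysed asymmetric arylation (Cd) and palladium-catalysed α-arylation (Cc) with a 4-bromo-2,3-diaryl-2,3-dihydrobenzofuran, itself made from a benzophenone hydrazone by rhodium-carbene C–H insertion.
5. Ring order: dihydrofuran (steps 6–7), dihydrocoumarin as temporary ring (steps 10–11, opened in steps 12–13), eight-membered ring (step 15), indane (step 16).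

Key step: step 16

Remark: the catalyst of step 6 is defined as the enantiomer that gives the drawn configuration. The sense of induction of the chiral catalyst of step 10 is assigned by analogy with the closest substrate classes; should it prove opposite, the antipodal ligand is used and nothing else changes.

## Route

Step 1
Reactants: 1 2-bromo-4,6-dimethoxybenzaldehyde; 2 3,5-dimethoxyphenylmagnesium chloride (commercial THF solution)
Product: 3 rac-(2-bromo-4,6-dimethoxyphenyl)(3,5-dimethoxyphenyl)methanol
Conditions: THF, −78 → 0 °C; aq NH4Cl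
Reagents that add atoms: none
Why: Grignard 1,2-addition to the aldehyde is faster at −78 °C than halogen–magnesium exchange at the aryl bromide; the new carbinol centre is racemic and is removed in step 2.

Step 2
Reactants: 3 rac-(2-bromo-4,6-dimethoxyphenyl)(3,5-dimethoxyphenyl)methanol
Product: 4 (2-bromo-4,6-dimethoxyphenyl)(3,5-dimethoxyphenyl)methanone
Conditions: activated MnO2 (excess), CH2Cl2, rt
Reagents that add atoms: none
Why: Activated MnO2 oxidizes the doubly benzylic alcohol to the benzophenone (benzylic alcohol oxidation) without touching the aryl bromide or the ethers.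

Step 3
Reactants: 4 (2-bromo-4,6-dimethoxyphenyl)(3,5-dimethoxyphenyl)methanone
Product: 5 (2-bromo-6-hydroxy-4-methoxyphenyl)(3,5-dimethoxyphenyl)methanone
Conditions: BCl3 (1.5 equiv), CH2Cl2, −78 → 0 °C; H2O
Reagents that add atoms: none
Why: BCl3 chelates between the ketone oxygen and the single methoxy group ortho to it, so only that ether is cleaved (chelation-controlled ortho-demethylation of an aryl ketone).

Step 4
Reactants: 5 (2-bromo-6-hydroxy-4-methoxyphenyl)(3,5-dimethoxyphenyl)methanone
Product: 6 {2-bromo-4-methoxy-6-[(4-methoxybenzyl)oxy]phenyl}(3,5-dimethoxyphenyl)methanone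
Conditions: 4-MeOC6H4CH2Cl, K2CO3, Bu4NI (cat.), DMF, 60 °C
Reagents that add atoms: 4-methoxybenzyl chloride, COc1ccc(CCl)cc1
Why: Williamson etherification of the phenol installs the benzylic CH2 that becomes Cf of the dihydrofuran.

Step 5
Reactants: 6 {2-bromo-4-methoxy-6-[(4-methoxybenzyl)oxy]phenyl}(3,5-dimethoxyphenyl)methanone
Product: 7 hydrazone of ketone 6
Conditions: N2H4·H2O (excess), AcOH (cat.), EtOH, 90 °C, sealed tube
Reagents that add atoms: hydrazine (used as hydrate), NN
Why: Acid-catalysed condensation of hydrazine with the hindered diaryl ketone (hydrazone formation) gives the precursor of the diazo compound.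

Step 6
Reactants: 7 hydrazone of ketone 6
Product: 9 (2R,3S)-4-bromo-3-(3,5-dimethoxyphenyl)-6-methoxy-2-(4-methoxyphenyl)-2,3-dihydro-1-benzofuran (cis isomer), via diaryldiazomethane 8 (not isolated)
Conditions: activated MnO2, CH2Cl2, 0 °C, filtration; then Rh2(PTAD)4 [dirhodium tetrakis(N-phthaloyl-1-adamantylglycinate)] (1 mol%) of the enantiomeric series that gives (2R,3S)-9, CH2Cl2, 0 °C → rt
Reagents that add atoms: none
Why: MnO2 dehydrogenates the hydrazone to the diaryldiazomethane, whose donor/donor rhodium carbene undergoes enantioselective intramolecular 1,5-insertion into the activated O–CH2–aryl bond (rhodium-carbene C–H insertion); the chiral carboxylate ligands set Cb (S) and, through the concerted insertion, the cis-disposed Cf (R).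

Step 7
Reactants: 9 (2R,3S)-4-bromo-3-(3,5-dimethoxyphenyl)-6-methoxy-2-(4-methoxyphenyl)-2,3-dihydro-1-benzofuran
Product: 10 (2S,3S)-4-bromo-3-(3,5-dimethoxyphenyl)-6-methoxy-2-(4-methoxyphenyl)-2,3-dihydro-1-benzofuran (trans isomer)
Conditions: CF3CO2H (1 equiv), CH2Cl2, 0 °C
Reagents that add atoms: none
Why: Acid reversibly ionizes the Cf–O bond to the 4-methoxybenzylic cation and reclosure gives the thermodynamically preferred trans-2,3-diaryl isomer (acid-mediated epimerization), so Cf becomes S while Cb is not involved.

Step 8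
Reactants: 10 (2S,3S)-4-bromo-3-(3,5-dimethoxyphenyl)-6-methoxy-2-(4-methoxyphenyl)-2,3-dihydro-1-benzofuran
Product: 11 2-[(2S,3S)-4-bromo-6-methoxy-2-(4-methoxyphenyl)-2,3-dihydro-1-benzofuran-3-yl]-4,6-dimethoxybenzaldehyde
Conditions: Cl2CHOMe (1.5 equiv), TiCl4 (2 equiv), CH2Cl2, −78 → −20 °C; H2O
Reagents that add atoms: dichloromethyl methyl ether, COC(Cl)Cl; water, O
Why: Rieche formylation should attack the most electron-rich ring, ring A, at one of its two equivalent positions ortho to Cb and para to a methoxy group, the ring B positions being deactivated by bromine.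

Step 9
Reactants: 11 2-[(2S,3S)-4-bromo-6-methoxy-2-(4-methoxyphenyl)-2,3-dihydro-1-benzofuran-3-yl]-4,6-dimethoxybenzaldehyde
Product: 12 (2S,3S)-4-bromo-3-[2-(dimethoxymethyl)-3,5-dimethoxyphenyl]-6-methoxy-2-(4-methoxyphenyl)-2,3-dihydro-1-benzofuran
Conditions: HC(OMe)3, pyridinium p-toluenesulfonate (cat.), MeOH, rt
Reagents that add atoms: trimethyl orthoformate, COC(OC)OC
Why: Acid-catalysed acetalization masks the aldehyde, which would otherwise be attacked by the enolate of step 11.

Step 10
Reactants: 13 5,7-dimethoxycoumarin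
Product: 14 (4R)-5,7-dimethoxy-4-(4-methoxyphenyl)chroman-2-one
Conditions: 4-MeOC6H4B(OH)2 (5 equiv), Rh(acac)(C2H4)2 (3 mol%), (R)-SEGPHOS (3.3 mol%), 1,4-dioxane/H2O (10:1), 60 °C
Reagents that add atoms: 4-methoxyphenylboronic acid, COc1ccc(B(O)O)cc1
Why: Rhodium-catalysed asymmetric conjugate addition of the arylboronic acid to the coumarin (Hayashi–Miyaura reaction), in which the aryl–rhodium species bound to (R)-SEGPHOS adds to one enantioface of C4 and so sets Cd as R.

Step 11
Reactants: 14 (4R)-5,7-dimethoxy-4-(4-methoxyphenyl)chroman-2-one; 12 (2S,3S)-4-bromo-3-[2-(dimethoxymethyl)-3,5-dimethoxyphenyl]-6-methoxy-2-(4-methoxyphenyl)-2,3-dihydro-1-benzofuran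
Product: 17 (3R,4R)-3-aryl-5,7-dimethoxy-4-(4-methoxyphenyl)chroman-2-one in which the 3-aryl group is the dihydrobenzofuran-4-yl unit of 12 (trans lactone), via lithium enolate 15 (not isolated), via chlorozinc enolate 16 (not isolated)
Conditions: LiHMDS, THF, −78 °C; ZnCl2, −78 → 0 °C; then 12, Pd(dba)2 (5 mol%), P(t-Bu)3 (10 mol%), THF, 60 °C
Reagents that add atoms: none
Why: Palladium-catalysed α-arylation of the lactone zinc enolate with the aryl bromide, the zinc enolate being mild enough to avoid ketene formation and Claisen condensation of the aryl lactone; the aryl group enters C3 anti to the C4 aryl group and the acidic α-aryl centre equilibrates to the trans lactone, which sets Cc as R.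

Step 12
Reactants: 17 trans lactone
Product: 19 lactol aldehyde (chroman-2-ol as anomer mixture with the ring A aldehyde set free), via lactol acetal 18 (not isolated)
Conditions: i-Bu2AlH (DIBAL-H, 1.2 equiv), CH2Cl2, −78 °C; then 1 M HCl, THF, rt
Reagents that add atoms: water, O
Why: DIBAL-H stops at the lactol because the aluminium hemiacetal is stable at −78 °C (partial lactone reduction) and the acidic work-up hydrolyses the dimethyl acetal; the lactol carbon is an anomer mixture that becomes sp2 in step 13.

Step 13
Reactants: 19 lactol aldehyde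
Product: 20 2-[(1R,2R)-2-{(2S,3S)-3-(2-ethenyl-3,5-dimethoxyphenyl)-6-methoxy-2-(4-methoxyphenyl)-2,3-dihydro-1-benzofuran-4-yl}-1-(4-methoxyphenyl)but-3-en-1-yl]-3,5-dimethoxyphenol (diene phenol)
Conditions: Ph3PCH3Br (6 equiv), KOt-Bu (5.5 equiv), THF, 0 °C → rt
Reagents that add atoms: methyltriphenylphosphonium bromide, C[P+](c1ccccc1)(c1ccccc1)c1ccccc1.[Br-]
Why: Wittig methylenation converts both the free aldehyde and, through its open hydroxy-aldehyde form, the lactol into vinyl groups in one operation, the slow release of the α-aryl aldehyde and the low temperature limiting epimerization at Cc.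

Step 14
Reactants: 20 diene phenol
Product: 21 diene triflate (trifluoromethanesulfonate of phenol 20)
Conditions: Tf2O (1.2 equiv), pyridine, CH2Cl2, −78 → 0 °C
Reagents that add atoms: trifluoromethanesulfonic anhydride, O=S(=O)(OS(=O)(=O)C(F)(F)F)C(F)(F)F
Why: Triflation of the ring C phenol turns the oxygen that served as lactone tether into the leaving group for the key step (aryl triflate formation).

Step 15
Reactants: 21 diene triflate
Product: 22 Z-cyclooctene aryl triflate (eight-membered ring made of two ring A carbons, Cb, two ring B carbons, Cc and the Ca=Ce double bond; Cb S, Cc R, Cd R, Cf S)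
Conditions: second-generation Hoveyda–Grubbs catalyst (10 mol%), toluene (2 mM), 90 °C
Reagents that add atoms: none
Why: Ring-closing metathesis of the ring A styrene with the vinyl group on Cc, held close by the congested dihydrobenzofuran, gives the eight-membered ring, in which the new alkene can only be Z.

Step 16
Reactants: 22 Z-cyclooctene aryl triflate
Product: 23 octamethyl ether of the target (Ca R; Cb S; Cc R; Cd R; Ce S; Cf S)
Conditions: Pd(OAc)2 (10 mol%), 1,1'-bis(diphenylphosphino)ferrocene (12 mol%), 4-MeOC6H4B(OH)2 (2.5 equiv, slow addition), K3PO4 (3 equiv), 1,4-dioxane/H2O (20:1), 90 °C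
Reagents that add atoms: 4-methoxyphenylboronic acid, COc1ccc(B(O)O)cc1
Why: Proposed new method: oxidative addition of zerovalent palladium into the ring C aryl triflate gives a cationic arylpalladium that adds syn, in a 5-exo-trig mode, across the Z-alkene of the eight-membered ring, forming the bond from ring C to Ce and closing the indane; the secondary benzylic palladium left at Ca cannot β-eliminate, because its only β-hydrogen (on Ce) is anti and its other neighbour is an aromatic carbon of ring A, so it survives until transmetalation with the arylboronic acid and stereoretentive reductive elimination install the 4-methoxyphenyl group. The closest known reaction type is the Heck cyclization–anion capture cascade (domino Heck–Suzuki), established for norbornene-type alkenes and for dearomative carbopalladations of indoles and benzofurans where syn β-hydride elimination is likewise blocked, but not for a medium-ring stilbene-type alkene. Ce is controlled by the Cc stereocentre: allylic 1,3-strain keeps the Cc–H bond in the alkene plane, so the aryl group tethered through Cd reaches Ce on the face anti to ring B and gives the trans ring fusion. Ca is controlled by the mechanism, since syn carbopalladation followed by retentive coupling places the new aryl group cis to ring C. The step needs carbopalladation to outrun direct Suzuki coupling of the triflate, which the intramolecular five-ring closure, the cationic triflate pathway and the slow addition of the boronic acid should secure.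

Step 17
Reactants: 23 octamethyl ether of the target
Product: 24 target CNP0193760.4
Conditions: BBr3 (excess), CH2Cl2, −78 °C → rt; MeOH, H2O
Reagents that add atoms: none
Why: BBr3 cleaves all eight aryl methyl ethers (Lewis-acid ether cleavage); should the dihydrofuran C–O bond ionize it recloses to the same, thermodynamically preferred trans isomer, and no other stereocentre is epimerizable.

## Compound list

1 | 2-bromo-4,6-dimethoxybenzaldehyde | O=Cc1c(Br)cc(OC)cc1OC | starting material
2 | 3,5-dimethoxyphenylmagnesium chloride | COc1cc(OC)cc([Mg]Cl)c1 | starting material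
3 | rac-(2-bromo-4,6-dimethoxyphenyl)(3,5-dimethoxyphenyl)methanol | COc1cc(OC)cc(C(O)c2c(Br)cc(OC)cc2OC)c1 | intermediate
4 | (2-bromo-4,6-dimethoxyphenyl)(3,5-dimethoxyphenyl)methanone | COc1cc(OC)cc(C(=O)c2c(Br)cc(OC)cc2OC)c1 | intermediate
5 | (2-bromo-6-hydroxy-4-methoxyphenyl)(3,5-dimethoxyphenyl)methanone | COc1cc(OC)cc(C(=O)c2c(Br)cc(OC)cc2O)c1 | intermediate
6 | {2-bromo-4-methoxy-6-[(4-methoxybenzyl)oxy]phenyl}(3,5-dimethoxyphenyl)methanone | COc1cc(OC)cc(C(=O)c2c(Br)cc(OC)cc2OCc2ccc(OC)cc2)c1 | intermediate
7 | hydrazone of ketone 6 | COc1cc(OC)cc(C(=NN)c2c(Br)cc(OC)cc2OCc2ccc(OC)cc2)c1 | intermediate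
8 | diaryldiazomethane from 7 | COc1cc(OC)cc(C(=[N+]=[N-])c2c(Br)cc(OC)cc2OCc2ccc(OC)cc2)c1 | intermediate
9 | (2R,3S)-4-bromo-3-(3,5-dimethoxyphenyl)-6-methoxy-2-(4-methoxyphenyl)-2,3-dihydro-1-benzofuran (cis) | COc1cc(OC)cc([C@H]2c3c(Br)cc(OC)cc3O[C@H]2c2ccc(OC)cc2)c1 | intermediate
10 | (2S,3S)-4-bromo-3-(3,5-dimethoxyphenyl)-6-methoxy-2-(4-methoxyphenyl)-2,3-dihydro-1-benzofuran (trans) | COc1cc(OC)cc([C@H]2c3c(Br)cc(OC)cc3O[C@@H]2c2ccc(OC)cc2)c1 | intermediate
11 | 2-[(2S,3S)-4-bromo-6-methoxy-2-(4-methoxyphenyl)-2,3-dihydro-1-benzofuran-3-yl]-4,6-dimethoxybenzaldehyde | COc1cc(OC)cc([C@H]2c3c(Br)cc(OC)cc3O[C@@H]2c2ccc(OC)cc2)c1C=O | intermediate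
12 | (2S,3S)-4-bromo-3-[2-(dimethoxymethyl)-3,5-dimethoxyphenyl]-6-methoxy-2-(4-methoxyphenyl)-2,3-dihydro-1-benzofuran | COc1cc(OC)cc([C@H]2c3c(Br)cc(OC)cc3O[C@@H]2c2ccc(OC)cc2)c1C(OC)OC | intermediate
13 | 5,7-dimethoxycoumarin | COc1cc(OC)c2ccc(=O)oc2c1 | starting material
14 | (4R)-5,7-dimethoxy-4-(4-methoxyphenyl)chroman-2-one | O=C1C[C@H](c2ccc(OC)cc2)c2c(OC)cc(OC)cc2O1 | intermediate
15 | lithium enolate of 14 | [Li]OC1=C[C@H](c2ccc(OC)cc2)c2c(OC)cc(OC)cc2O1 | intermediate
16 | chlorozinc enolate of 14 | Cl[Zn]OC1=C[C@H](c2ccc(OC)cc2)c2c(OC)cc(OC)cc2O1 | intermediate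
17 | (3R,4R)-3-{(2S,3S)-3-[2-(dimethoxymethyl)-3,5-dimethoxyphenyl]-6-methoxy-2-(4-methoxyphenyl)-2,3-dihydro-1-benzofuran-4-yl}-5,7-dimethoxy-4-(4-methoxyphenyl)chroman-2-one | COc1cc(OC)cc([C@H]2c3c([C@@H]4C(=O)Oc5cc(OC)cc(OC)c5[C@H]4c4ccc(OC)cc4)cc(OC)cc3O[C@@H]2c2ccc(OC)cc2)c1C(OC)OC | intermediate
18 | lactol acetal (chroman-2-ol of 17, anomer mixture) | COc1cc(OC)cc([C@H]2c3c([C@@H]4C(O)Oc5cc(OC)cc(OC)c5[C@H]4c4ccc(OC)cc4)cc(OC)cc3O[C@@H]2c2ccc(OC)cc2)c1C(OC)OC | intermediate
19 | lactol aldehyde (18 with the acetal hydrolysed) | COc1cc(OC)cc([C@H]2c3c([C@@H]4C(O)Oc5cc(OC)cc(OC)c5[C@H]4c4ccc(OC)cc4)cc(OC)cc3O[C@@H]2c2ccc(OC)cc2)c1C=O | intermediate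
20 | 2-[(1R,2R)-2-{(2S,3S)-3-(2-ethenyl-3,5-dimethoxyphenyl)-6-methoxy-2-(4-methoxyphenyl)-2,3-dihydro-1-benzofuran-4-yl}-1-(4-methoxyphenyl)but-3-en-1-yl]-3,5-dimethoxyphenol | COc1cc(OC)cc([C@H]2c3c([C@H](C=C)[C@H](c4ccc(OC)cc4)c4c(OC)cc(OC)cc4O)cc(OC)cc3O[C@@H]2c2ccc(OC)cc2)c1C=C | intermediate
21 | trifluoromethanesulfonate of phenol 20 | COc1cc(OC)cc([C@H]2c3c([C@H](C=C)[C@H](c4ccc(OC)cc4)c4c(OC)cc(OC)cc4OS(=O)(=O)C(F)(F)F)cc(OC)cc3O[C@@H]2c2ccc(OC)cc2)c1C=C | intermediate
22 | Z-cyclooctene aryl triflate (Cb S, Cc R, Cd R, Cf S; Ca=Ce double bond) | COc1cc(OC)cc2c1/C=C\[C@H]([C@H](c1ccc(OC)cc1)c1c(OC)cc(OC)cc1OS(=O)(=O)C(F)(F)F)c1cc(OC)cc3O[C@H](c4ccc(OC)cc4)[C@@H]2c13 | intermediate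
23 | octamethyl ether of the target (Ca R, Cb S, Cc R, Cd R, Ce S, Cf S) | COc1ccc([C@@H]2c3c(OC)cc(OC)cc3[C@H]3c4c(cc(OC)cc4[C@H]4[C@H](c5ccc(OC)cc5)c5c(OC)cc(OC)cc5[C@H]24)O[C@@H]3c2ccc(OC)cc2)cc1 | intermediate
24 | CNP0193760.4 (Ca R, Cb S, Cc R, Cd R, Ce S, Cf S) | Oc1ccc([C@@H]2c3c(O)cc(O)cc3[C@H]3c4c(cc(O)cc4[C@H]4[C@H](c5ccc(O)cc5)c5c(O)cc(O)cc5[C@H]24)O[C@@H]3c2ccc(O)cc2)cc1 | target

## Step count and risks

Total step count: 17. Longest linear sequence: 16 steps (steps 1–9 and 11–17, from aldehyde 1); step 10 is a one-step side branch.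

Steps most likely to fail:

Step 16 (proposed new method). The carbopalladation may take the other alkene face and give the cis-fused epimer, or transmetalation may come first and give the simple biaryl.

Step 11. Oxidative addition or transmetalation may be too slow at two congested centres, and the aryl lactone enolate may decompose by ketene formation or self-condensation before it couples. The fallback inverts the polarity; it sets out from lactone 14 and bromide 12 and comes back at 17. Lactone 14 is brominated through its trimethylsilyl ketene acetal (LiHMDS, Me3SiCl, −78 °C; then N-bromosuccinimide) to the 3-bromolactone F1. Bromide 12 is converted by bromine–lithium exchange and transmetalation (n-BuLi, THF, −78 °C; ZnCl2) into the arylzinc chloride F2. A nickel-catalysed Negishi coupling of the secondary α-bromo ester with the arylzinc (NiCl2·glyme, 4,4'-di-tert-butyl-2,2'-bipyridine, THF/DMA, 0 °C → rt), which runs through the α-carbonyl radical and should give the thermodynamically preferred trans lactone, returns to 17.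

Step 15. Both vinyl groups are hindered, so initiation may be slow and intermolecular metathesis may compete with closure of the eight-membered ring. The fallback closes the ring by reductive carbonyl coupling; it sets out from lactol aldehyde 19 and comes back at 22. Intramolecular McMurry coupling of the aldehyde with the lactol in its open form (TiCl3(DME)1.5, Zn–Cu, DME, reflux, high dilution) should give the Z-cyclooctene phenol F3, and triflation (Tf2O, pyridine, CH2Cl2, 0 °C) returns to 22.

Further compounds
F1 | step 11 | (4R)-3-bromo-5,7-dimethoxy-4-(4-methoxyphenyl)chroman-2-one (C3 epimer mixture) | O=C1C(Br)[C@H](c2ccc(OC)cc2)c2c(OC)cc(OC)cc2O1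
F2 | step 11 | arylzinc chloride from bromide 12 | COc1cc(OC)cc([C@H]2c3c([Zn]Cl)cc(OC)cc3O[C@@H]2c2ccc(OC)cc2)c1C(OC)OC
F3 | step 15 | Z-cyclooctene phenol (22 with OH in place of the triflate) | COc1cc(OC)cc2c1/C=C\[C@H]([C@H](c1ccc(OC)cc1)c1c(OC)cc(OC)cc1O)c1cc(OC)cc3O[C@H](c4ccc(OC)cc4)[C@@H]2c13
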